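**Assumption:** the target has no stereocentre and no stereogenic double bond (both alkenes end in CMe2), so it is achiral and "single enantiomer" needs no stereocontrol.

## Retrosynthetic overview

1. Avoided: Friedel–Crafts acylation of phloroglucinol, then electrophilic C-prenylation and selective O-methylation.
2. Target 15 ⇒ bis(O-prenyl) ether 9 by a double Claisen/Cope (para-Claisen) cascade. One operation makes both C-prenyl bonds and unveils both chelated phenols.
3. 9 ⇒ 2,6-difluoro-4-methoxybenzophenone 5 + prenol 6 by double SNAr. Fluorine is the phenol surrogate, and each oxygen arrives already carrying its prenyl group, so the three phenols never need to be differentiated.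
4. 5 ⇒ 3,5-difluoroanisole 1 + silyl-protected 3-hydroxybenzaldehyde 2 by fluorine-directed ortho-lithiation, 1,2-addition and oxidation.
5. No ring is formed: both benzene rings are bought intact. Bond order is diaryl C–C, then two C–O, then two C–C (prenyl).

## Route

**Step 1**
Reactants: 1 3,5-difluoroanisole; 2 3-[(tert-butyldimethylsilyl)oxy]benzaldehyde
Product: 4 rac-(2,6-difluoro-4-methoxyphenyl){3-[(tert-butyldimethylsilyl)oxy]phenyl}methanol, via 2,6-difluoro-4-methoxyphenyllithium 3 (not isolated)
Conditions: n-BuLi (1.05 equiv), THF, −78 °C, 1 h; then 2, −78 °C, 1 h; sat. aq NH4Cl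
Reagents that add atoms: none
Why: Directed ortho-metalation removes the most acidic proton, the one flanked by both fluorines, and the aryllithium (held at −78 °C to suppress LiF loss to an aryne) adds 1,2 to the aldehyde; the carbinol centre is racemic and is erased in step 2.

**Step 2**
Reactants: 4 rac-(2,6-difluoro-4-methoxyphenyl){3-[(tert-butyldimethylsilyl)oxy]phenyl}methanol
Product: 5 (2,6-difluoro-4-methoxyphenyl){3-[(tert-butyldimethylsilyl)oxy]phenyl}methanone
Conditions: Dess–Martin periodinane (1.3 equiv), CH2Cl2, rt, 1 h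
Reagents that add atoms: none
Why: Dess–Martin oxidation of a doubly benzylic secondary alcohol gives the diaryl ketone under near-neutral conditions that leave the aryl silyl ether and the aryl fluorides untouched.

**Step 3**
Reactants: 5 (2,6-difluoro-4-methoxyphenyl){3-[(tert-butyldimethylsilyl)oxy]phenyl}methanone; 6 3-methylbut-2-en-1-ol (prenol, used as its sodium alkoxide)
Product: 9 (3-hydroxyphenyl)[4-methoxy-2,6-bis(3-methylbut-2-enyloxy)phenyl]methanone, via desilylated difluoroketone sodium phenolate 7 (not isolated), via monofluoro mono-prenyl ether sodium phenolate 8 (not isolated)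
Conditions: 6 (6 equiv), NaH (5 equiv), THF–DMPU (4:1), 0 → 65 °C; sat. aq NH4Cl
Reagents that add atoms: none
Why: Double nucleophilic aromatic substitution (SNAr, addition–elimination) displaces both fluorides ortho to the ketone by prenyl alkoxide, while the same alkoxide removes the aryl TBS group by trans-silylation; the freed 3'-phenoxide stays unalkylated because no alkylating agent is present.

**Step 4**
Reactants: 9 (3-hydroxyphenyl)[4-methoxy-2,6-bis(3-methylbut-2-enyloxy)phenyl]methanone
Product: 15 [2,6-dihydroxy-4-methoxy-3,5-bis(3-methylbut-2-enyl)phenyl](3-hydroxyphenyl)methanone, via first ortho-dienone 10 (not isolated), via first para-dienone 11 (not isolated), via mono-rearranged phenol 12 (not isolated), via second ortho-dienone 13 (not isolated), via second para-dienone 14 (not isolated)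
Conditions: PhNEt2, 200 °C, sealed tube, Ar, 3 h
Reagents that add atoms: none
Why: Tandem aromatic Claisen/Cope (para-Claisen) rearrangement run twice in one pot: the first O-prenyl group shifts [3,3] to the flanked ortho carbon to give crowded dienone 10, whose Cope shift to the para carbon restores a linear prenyl group faster than enolisation (the known behaviour of O-prenyl ethers of 2-acyl-3,5-dialkoxyphenols), and the second ether, now with both ortho positions blocked, can only deliver a linear prenyl group to the last free carbon; it is a pure isomerisation and creates no stereocentre.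

## Compound list

1 | 3,5-difluoroanisole | COc1cc(F)cc(F)c1 | starting material
2 | 3-[(tert-butyldimethylsilyl)oxy]benzaldehyde | CC(C)(C)[Si](C)(C)Oc1cccc(C=O)c1 | starting material
3 | 2,6-difluoro-4-methoxyphenyllithium | COc1cc(F)c([Li])c(F)c1 | intermediate
4 | rac-(2,6-difluoro-4-methoxyphenyl){3-[(tert-butyldimethylsilyl)oxy]phenyl}methanol | COc1cc(F)c(C(O)c2cccc(O[Si](C)(C)C(C)(C)C)c2)c(F)c1 | intermediate
5 | (2,6-difluoro-4-methoxyphenyl){3-[(tert-butyldimethylsilyl)oxy]phenyl}methanone | COc1cc(F)c(C(=O)c2cccc(O[Si](C)(C)C(C)(C)C)c2)c(F)c1 | intermediate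
6 | 3-methylbut-2-en-1-ol (prenol) | CC(C)=CCO | starting material
7 | sodium 3-(2,6-difluoro-4-methoxybenzoyl)phenolate | COc1cc(F)c(C(=O)c2cccc([O-])c2)c(F)c1.[Na+] | intermediate
8 | sodium 3-[2-fluoro-4-methoxy-6-(3-methylbut-2-enyloxy)benzoyl]phenolate | COc1cc(F)c(C(=O)c2cccc([O-])c2)c(OCC=C(C)C)c1.[Na+] | intermediate
9 | (3-hydroxyphenyl)[4-methoxy-2,6-bis(3-methylbut-2-enyloxy)phenyl]methanone | COc1cc(OCC=C(C)C)c(C(=O)c2cccc(O)c2)c(OCC=C(C)C)c1 | intermediate
10 | rac-2-(3-hydroxybenzoyl)-5-methoxy-6-(2-methylbut-3-en-2-yl)-3-(3-methylbut-2-enyloxy)cyclohexa-2,4-dien-1-one | O=C1C(C(C)(C)C=C)C(OC)=CC(OCC=C(C)C)=C1C(=O)c1cccc(O)c1 | intermediate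
11 | rac-2-(3-hydroxybenzoyl)-5-methoxy-4-(3-methylbut-2-enyl)-3-(3-methylbut-2-enyloxy)cyclohexa-2,5-dien-1-one | O=C1C=C(OC)C(CC=C(C)C)C(OCC=C(C)C)=C1C(=O)c1cccc(O)c1 | intermediate
12 | [6-hydroxy-4-methoxy-3-(3-methylbut-2-enyl)-2-(3-methylbut-2-enyloxy)phenyl](3-hydroxyphenyl)methanone | COc1cc(O)c(C(=O)c2cccc(O)c2)c(OCC=C(C)C)c1CC=C(C)C | intermediate
13 | rac-3-hydroxy-2-(3-hydroxybenzoyl)-5-methoxy-6-(2-methylbut-3-en-2-yl)-6-(3-methylbut-2-enyl)cyclohexa-2,4-dien-1-one | O=C1C(CC=C(C)C)(C(C)(C)C=C)C(OC)=CC(O)=C1C(=O)c1cccc(O)c1 | intermediate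
14 | rac-3-hydroxy-2-(3-hydroxybenzoyl)-5-methoxy-4,6-bis(3-methylbut-2-enyl)cyclohexa-2,5-dien-1-one | O=C1C(CC=C(C)C)=C(OC)C(CC=C(C)C)C(O)=C1C(=O)c1cccc(O)c1 | intermediate
15 | [2,6-dihydroxy-4-methoxy-3,5-bis(3-methylbut-2-enyl)phenyl](3-hydroxyphenyl)methanone (CNP0425861.0) | COc1c(CC=C(C)C)c(O)c(C(=O)c2cccc(O)c2)c(O)c1CC=C(C)C | target

## Step count and risk

Total steps: 4. Longest linear sequence: 4 (1 → 4 → 5 → 9 → 15).

**Most likely to fail, in order:**

**Step 4.** The risk is that dienone 10 enolises before its Cope shift, which would give 1,1-dimethylallyl (reverse-prenyl) isomers instead of linear prenyl groups. The fallback sets out from 5 and comes back at 15. Ketone 5 is treated with sodium allyloxide (allyl alcohol, NaH, THF–DMPU) as in step 3 to give (3-hydroxyphenyl)[4-methoxy-2,6-bis(prop-2-enyloxy)phenyl]methanone F1. Thermal Claisen rearrangement (PhNEt2, 200 °C) then gives [2,6-dihydroxy-4-methoxy-3,5-bis(prop-2-enyl)phenyl](3-hydroxyphenyl)methanone F2; here ortho and para delivery give the same unbranched allyl group, so no constitutional ambiguity exists. Double olefin cross-metathesis of F2 with 2-methylbut-2-ene (Grubbs II, CH2Cl2, 40 °C) turns both allyl groups into prenyl groups and gives 15.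

**Step 3.** The risks are a sluggish second substitution on the twisted, increasingly electron-rich ketone, alkoxide attack at the carbonyl (aryl–CO cleavage or hydride-transfer reduction), and phenoxide 7 acting as a competing nucleophile. The fallback sets out from 6 and comes back at 9, moving the SNAr to a nitrile. Sodium prenyloxide from 6 displaces both fluorides of commercial 2,6-difluoro-4-methoxybenzonitrile F3 to give 4-methoxy-2,6-bis(3-methylbut-2-enyloxy)benzonitrile F4. Commercial (3-bromophenoxy)(tert-butyl)dimethylsilane F5 is converted by Br/Li exchange (n-BuLi, THF, −78 °C) into {3-[(tert-butyldimethylsilyl)oxy]phenyl}lithium F6. F6 adds to the nitrile of F4 and, after aqueous quench, gives 1-{3-[(tert-butyldimethylsilyl)oxy]phenyl}-1-[4-methoxy-2,6-bis(3-methylbut-2-enyloxy)phenyl]methanimine F7. Hydrolysis (1 M HCl, THF, rt) gives {3-[(tert-butyldimethylsilyl)oxy]phenyl}[4-methoxy-2,6-bis(3-methylbut-2-enyloxy)phenyl]methanone F8, and TBAF (THF, 0 °C) then gives 9.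

**Step 1.** The risks are LiF elimination from 3 to an aryne if the temperature rises, and any lithiation next to the methoxy group. The fallback sets out from 2 and comes back at 4, replacing deprotonation by halogen–magnesium exchange. Commercial 2-bromo-1,3-difluoro-5-methoxybenzene F9 is treated with i-PrMgCl·LiCl (THF, −20 °C) to give (2,6-difluoro-4-methoxyphenyl)magnesium chloride F10. Its metal position is fixed by the bromine and it is far less prone to fluoride loss; it adds to aldehyde 2 to give 4.

## Further compounds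

F1 | step 4 | (3-hydroxyphenyl)[4-methoxy-2,6-bis(prop-2-enyloxy)phenyl]methanone | COc1cc(OCC=C)c(C(=O)c2cccc(O)c2)c(OCC=C)c1
F2 | step 4 | [2,6-dihydroxy-4-methoxy-3,5-bis(prop-2-enyl)phenyl](3-hydroxyphenyl)methanone | COc1c(CC=C)c(O)c(C(=O)c2cccc(O)c2)c(O)c1CC=C
F3 | step 3 | 2,6-difluoro-4-methoxybenzonitrile | COc1cc(F)c(C#N)c(F)c1
F4 | step 3 | 4-methoxy-2,6-bis(3-methylbut-2-enyloxy)benzonitrile | COc1cc(OCC=C(C)C)c(C#N)c(OCC=C(C)C)c1
F5 | step 3 | (3-bromophenoxy)(tert-butyl)dimethylsilane | CC(C)(C)[Si](C)(C)Oc1cccc(Br)c1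
F6 | step 3 | {3-[(tert-butyldimethylsilyl)oxy]phenyl}lithium | CC(C)(C)[Si](C)(C)Oc1cccc([Li])c1
F7 | step 3 | 1-{3-[(tert-butyldimethylsilyl)oxy]phenyl}-1-[4-methoxy-2,6-bis(3-methylbut-2-enyloxy)phenyl]methanimine | COc1cc(OCC=C(C)C)c(C(=N)c2cccc(O[Si](C)(C)C(C)(C)C)c2)c(OCC=C(C)C)c1
F8 | step 3 | {3-[(tert-butyldimethylsilyl)oxy]phenyl}[4-methoxy-2,6-bis(3-methylbut-2-enyloxy)phenyl]methanone | COc1cc(OCC=C(C)C)c(C(=O)c2cccc(O[Si](C)(C)C(C)(C)C)c2)c(OCC=C(C)C)c1
F9 | step 1 | 2-bromo-1,3-difluoro-5-methoxybenzene | COc1cc(F)c(Br)c(F)c1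
F10 | step 1 | (2,6-difluoro-4-methoxyphenyl)magnesium chloride | COc1cc(F)c([Mg]Cl)c(F)c1
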